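The data stem from a simulated flask from invented constants, and the scatter is random.

The ratio I followed is the odds ω: J made over Z not yet converted, with bound and free read together. I needed it before charging the delta flask. The decision was whether to raise E to 21.0 mM, with Z kept at 200 mM and the stop at 52 h, when the eta run at 12.0 mM had already turned 69.4% of its Z by then.

| flask | Z | E | time |
|---|---|---|---|
| theta | 200 mM | 6.00 mM |  |
| beta | 80.0 mM | 6.00 mM |  |
| eta | 200 mM | 12.0 mM |  |
| zeta | 400 mM | 6.00 mM |  |
| delta | 200 mM | 21.0 mM | 52 h |

- theta run (time / h: [J] / mM): 8.7: 8.4; 17: 17.5; 26: 30.8; 35: 58.1; 43: 82.3; 52: 109.2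
- beta run (time / h: [J] / mM): 8.7: 4.4; 17: 2.9; 26: 7.6; 35: 3.0; 43: 7.6; 52: 10.5
- eta run (time / h: [J] / mM): 8.7: 12.1; 17: 31.8; 26: 54.4; 35: 86.6; 43: 116.6; 52: 138.8
- zeta run (time / h: [J] / mM): 8.7: 29.4; 17: 89.2; 26: 201.7; 35: 307.4; 43: 358.4; 52: 389.5

(each reading ± 2 mM)

- the exponent of [Z] in the starting rate at the charge of the theta run (at the point where two percent of the Z have become J) (one fixed amount of J, the same in the runs compared)
- the exponent of [E] in the starting rate at the charge of the theta run (at the point where two percent of the Z have become J)
- the beta run starts with 120 mM less of Z than the theta run, and with no J. Compared where both hold the same amount of Z, once fifteen percent of what the beta run was charged with has turned into J, is the beta run faster, slower or alike (within a tenth)?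
- J in the delta run at 52 h, as a share of the Z charged
- which of these the readings show (the catalyst rests as a dimer / the product binds the substrate / the catalyst dies by itself / the product speeds the reaction)

- Overall: Z -> J, with E as catalyst.
- Constant volume, constant temperature.
- Bound and free are read together.
- An order is taken over about fifteen percent of the charge, up and down.

The theta run made J faster between 35 h and 43 h, at 3.02 mM h⁻¹, than over its first 8.7 h, at 0.966 mM h⁻¹, although it held less Z. I read this as autocatalysis: J speeds its own formation. In growth with a rate proportional to Z times J, ω multiplies steadily with time, and with a small start-up source ω at a given time scales roughly with that source. So I compared the eta and theta runs, which had equal Z and a ratio of 2.00 in E, at equal times. Their odds stood in the ratio 2.05 at 26 h, 2.00 at 43 h and 1.89 at 52 h.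

My rule, with Z charge and time held fixed, was therefore that ω goes with E. The quantity I carried was w, the odds per mM of E at 52 h, with the Z charge at 200 mM. The theta run read 0.200 mM⁻¹ and the eta run 0.189 mM⁻¹, so I took their mean, 0.195 mM⁻¹. For the delta flask this gave ω = 4.09, and ω/(1+ω) gave a share of 80.4%, which is 11 percentage points above the eta run. I decided to charge it and leave the stop where it was.

The forecast gave an order in Z of 1.3 (0.9 to 1.8), an order in E of 0.5 (0.3 to 0.85), the beta run slower, the product speeds the reaction, and 90% (80% to 96%) for the delta run, higher than my share, from “A logistic fit scaled by 3.5^0.5 gives about 181 mM J”.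

The simulation gave orders of 1.6 in Z and 0.70 in E, the beta run slower at a rate ratio of 0.12, the product speeds the reaction, and 80.7% for the delta run.

    E + Z ⇌ EZ, settled at all times (0.9060 M⁻¹)
    EZ + Z ⇌ EZ2, settled at all times (0.9650 M⁻¹)
    EZ2 → J + EZ (3.600 h⁻¹)
    Z + J → 2 J (0.3139 M⁻¹ h⁻¹)

In the delta run, the odds per mM of E came to 0.199 mM⁻¹, against the 0.195 mM⁻¹ I had carried. The conversion of Z + J into 2 J holds that value up. The same delta run with that step taken away reached 36.2% of its Z at 52 h. Its w was 0.0270 mM⁻¹, lower by a factor of 7.37.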